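**Retrosynthetic overview**
1. The ester carbonyl carbon on C8 and the aldehyde carbon C11 on C9 are 1,4-related through the C8–C9 bond of ring B (C5, C6, C7, C8, C9, C10); such a pair arises when two enol-type carbons are joined oxidatively.
2. C8–C9 is therefore cut last: ring B closes by anodic coupling of a C7/C8 β-keto ester (arm on C5) with a C9=C11 methyl enol ether (arm on C10) on a finished ring A; enol triflate reduction and deprotection follow.
3. On ring A the keto ester comes from a 2-(pivaloyloxy)ethyl arm, the enol ether from an allyl group (ozonolysis, acetal, elimination of methanol), C3–Cl from invertive chlorination of a C3α alcohol, and the C1/C3 carbinols from catalyst-controlled borylation and ketone reduction of an enone.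
4. The quaternary carbons C10 and C4 come from two α'-dialkylations (methyl, then the allyl-type group anti to the C5 arm) on either side of a Wharton 1,3-enone transposition; the ring itself comes from an organocatalytic Michael/aldol annulation that sets C5.
5. Ring order: ring A first (step 7), ring B last (step 25).

Key step: step 25

Remark on notation: locants C1–C11 are those of the target (ring A = C1, C2, C3, C4, C5, C10; C11 = formyl carbon); β is the face of the C10 methyl group in the target, α the opposite face.
Assumption: in the catalyst-controlled steps 7 and 18 the catalyst hand named is the one expected to give the drawn isomer (derived from the usual shielding models); the antipode is used if the sense proves opposite. In step 16, where the hand is not derivable in this way, whichever ligand enantiomer delivers the drawn isomer is taken. The enol ether of step 20 is expected as an E/Z mixture, is drawn E, and both isomers should converge in step 25.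

**Side-chain bromide (steps 1–4)**

Step 1
Reactants: 1 2-methylbut-3-yn-2-ol
Product: 2 triethyl[(2-methylbut-3-yn-2-yl)oxy]silane
Conditions: Et3SiCl, imidazole, DMAP (cat.), DMF, rt
Reagents that add atoms: chlorotriethylsilane, CC[Si](Cl)(CC)CC
Why: Imidazole-promoted silyl ether formation masks the tertiary hydroxyl, which would otherwise quench the acetylide here and the enolate in step 15.

Step 2
Reactants: 2 triethyl[(2-methylbut-3-yn-2-yl)oxy]silane
Product: 4 4-methyl-4-(triethylsilyloxy)pent-2-yn-1-ol, via lithium acetylide 3 (not isolated)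
Conditions: n-BuLi, THF, −78 °C; (CH2O)n, −78 °C → rt
Reagents that add atoms: formaldehyde (as paraformaldehyde), C=O; n-butyllithium, [Li]CCCC (lithium of 3 only)
Why: Deprotonation of the terminal alkyne and 1,2-addition of the acetylide to formaldehyde (acetylide hydroxymethylation) adds the carbinol carbon.

Step 3
Reactants: 4 4-methyl-4-(triethylsilyloxy)pent-2-yn-1-ol
Product: 5 (E)-4-methyl-4-(triethylsilyloxy)pent-2-en-1-ol
Conditions: LiAlH4, THF, 0 °C
Reagents that add atoms: none
Why: trans-Hydroalumination of the propargylic alcohol through a cyclic alkoxyaluminate, then protonolysis, should give only the E alkene; the low temperature disfavours loss of the γ-silyloxy group.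

Step 4
Reactants: 5 (E)-4-methyl-4-(triethylsilyloxy)pent-2-en-1-ol
Product: 6 (E)-1-bromo-4-methyl-4-(triethylsilyloxy)pent-2-ene
Conditions: CBr4, PPh3, CH2Cl2, 0 °C
Reagents that add atoms: tetrabromomethane, BrC(Br)(Br)Br
Why: Appel bromination displaces the activated primary allylic oxygen by SN2 at the unhindered CH2 under neutral conditions, so the silyl ether and the alkene geometry are kept.

**Ring A (steps 5–24)**

Step 5
Reactants: 7 but-3-en-1-ol
Product: 8 but-3-en-1-yl pivalate
Conditions: pivaloyl chloride, pyridine, CH2Cl2, 0 °C → rt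
Reagents that add atoms: pivaloyl chloride, CC(C)(C)C(Cl)=O
Why: Acylation installs a pivalate, an ester without α-hydrogens that should resist enolates, alkaline peroxide and hydrazine, and that is removed reductively in step 21.

Step 6
Reactants: 8 but-3-en-1-yl pivalate; 9 (E)-but-2-enal
Product: 10 (E)-5-oxopent-3-en-1-yl pivalate
Conditions: second-generation Hoveyda–Grubbs catalyst (3 mol%), excess 9, CH2Cl2, 40 °C
Reagents that add atoms: none
Why: Olefin cross-metathesis of a terminal alkene with excess crotonaldehyde releases propene and should give the conjugated E enal as the thermodynamic product.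

Step 7
Reactants: 10 (E)-5-oxopent-3-en-1-yl pivalate; 11 tert-butyl 3-oxobutanoate
Product: 13 (R)-5-[2-(pivaloyloxy)ethyl]cyclohex-2-en-1-one, via Michael adduct 12 (not isolated)
Conditions: (R)-2-{bis[3,5-bis(trifluoromethyl)phenyl](trimethylsilyloxy)methyl}pyrrolidine (10 mol%), PhCO2H (10 mol%), toluene, rt; then TsOH·H2O (20 mol%), 80 °C
Reagents that add atoms: none
Why: Iminium-catalysed Michael addition of the keto ester, in which the diarylmethyl silyl ether group of the catalyst shields one face of the enal and so sets C5, is followed by acid-mediated intramolecular aldol condensation, tert-butyl ester cleavage and decarboxylation, which close ring A.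

Step 8
Reactants: 13 (R)-5-[2-(pivaloyloxy)ethyl]cyclohex-2-en-1-one
Product: 15 C10-methyl enone, via lithium dienolate 14 (not isolated)
Conditions: LiN(i-Pr)2, THF, −78 °C; MeI, −78 → −20 °C
Reagents that add atoms: iodomethane, CI; lithium diisopropylamide, [Li]N(C(C)C)C(C)C (lithium of 14 only)
Why: Kinetic α'-deprotonation gives the cross-conjugated dienolate, which is methylated at C10 (enolate alkylation); the C10 configuration is of no consequence because this carbon is enolised again in step 9.

Step 9
Reactants: 15 C10-methyl enone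
Product: 17 C10β-methyl C10α-allyl enone, via lithium dienolate 16 (not isolated)
Conditions: LiN(i-Pr)2, THF, −78 °C; allyl bromide, DMPU, −78 → 0 °C
Reagents that add atoms: allyl bromide, C=CCBr; lithium diisopropylamide, [Li]N(C(C)C)C(C)C (lithium of 16 only)
Why: Alkylation of the tetrasubstituted α'-enolate should occur anti to the vicinal C5 arm, which sets the C10 quaternary centre with methyl cis and allyl trans to that arm.

Step 10
Reactants: 17 C10β-methyl C10α-allyl enone
Product: 19 C10α-(2,2-dimethoxyethyl) enone, via aldehyde 18 (not isolated)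
Conditions: O3, CH2Cl2/MeOH, −78 °C (to first excess); Me2S, −78 °C → rt; then HC(OMe)3, PPTS, rt
Reagents that add atoms: methanol, CO; trimethyl orthoformate, COC(OC)OC; ozone, [O-][O+]=O (oxygen of 18 only)
Why: Ozonolysis cleaves the electron-rich terminal alkene much faster than the conjugated enone alkene, and the resulting aldehyde is acetalised in the same pot because it is far more electrophilic than the hindered conjugated ketone.

Step 11
Reactants: 19 C10α-(2,2-dimethoxyethyl) enone
Product: 20 C2,C3-epoxy ketone
Conditions: 30% H2O2, NaOH (0.2 equiv), MeOH, 0 °C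
Reagents that add atoms: hydrogen peroxide, OO
Why: Weitz–Scheffer nucleophilic epoxidation of the enone; the epoxide (drawn anti to the C5 arm) is only a relay, since its carbinol centre is oxidised in step 13.

Step 12
Reactants: 20 C2,C3-epoxy ketone
Product: 21 C3 allylic alcohol
Conditions: N2H4·H2O, AcOH (cat.), MeOH, 0 °C → rt
Reagents that add atoms: none
Why: Wharton transposition: the hydrazone opens the epoxide to a vinyl diazene that loses N2, which moves the oxygen to C3 and the alkene to C1=C2.

Step 13
Reactants: 21 C3 allylic alcohol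
Product: 22 transposed C3 enone
Conditions: Dess–Martin periodinane, NaHCO3, CH2Cl2, 0 °C → rt
Reagents that add atoms: none
Why: Dess–Martin oxidation of the allylic alcohol gives the enone whose only enolisable α'-position is C4, C10 being quaternary.

Step 14
Reactants: 22 transposed C3 enone
Product: 24 C4-methyl enone, via lithium dienolate 23 (not isolated)
Conditions: LiN(i-Pr)2, THF, −78 °C; MeI, −78 → −20 °C
Reagents that add atoms: iodomethane, CI; lithium diisopropylamide, [Li]N(C(C)C)C(C)C (lithium of 23 only)
Why: Kinetic α'-enolate methylation at C4; the new centre is enolised again in step 15, so its configuration does not matter.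

Step 15
Reactants: 24 C4-methyl enone; 6 (E)-1-bromo-4-methyl-4-(triethylsilyloxy)pent-2-ene
Product: 26 fully alkylated ring A enone, via lithium dienolate 25 (not isolated)
Conditions: LiN(i-Pr)2, THF, −78 °C; 6, DMPU, −78 → 0 °C
Reagents that add atoms: lithium diisopropylamide, [Li]N(C(C)C)C(C)C (lithium of 25 only)
Why: SN2 alkylation of the tetrasubstituted enolate by the primary allylic bromide, again anti to the C5 arm, sets the C4 quaternary centre with methyl cis and side chain trans to the arm.

Step 16
Reactants: 26 fully alkylated ring A enone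
Product: 28 C1α-hydroxy ketone, via boryl ketone 27 (not isolated)
Conditions: CuCl (5 mol%), NaOt-Bu (10 mol%), QuinoxP* (6 mol%, the one enantiomer that gives 27), B2pin2, MeOH, THF, rt; then 30% H2O2, pH 7 phosphate buffer, 0 °C
Reagents that add atoms: hydrogen peroxide, OO; bis(pinacolato)diboron, CC1(C)OB(OC1(C)C)B1OC(C)(C)C(C)(C)O1 (boron of 27 only)
Why: Copper-catalysed conjugate borylation, with the chiral bisphosphine directing the boryl group to the α face of C1, followed by stereoretentive oxidation of the C–B bond, gives the β-hydroxy ketone with the C1 oxygen α.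

Step 17
Reactants: 28 C1α-hydroxy ketone
Product: 29 C1α-triethylsilyloxy ketone
Conditions: Et3SiCl, imidazole, DMAP (cat.), DMF, rt
Reagents that add atoms: chlorotriethylsilane, CC[Si](Cl)(CC)CC
Why: Silyl ether formation on the only free hydroxyl under weakly basic conditions, which avoids both silyl triflates (they would attack the acetal) and β-elimination.

Step 18
Reactants: 29 C1α-triethylsilyloxy ketone
Product: 30 C3α-alcohol
Conditions: (S)-2-methyl-CBS-oxazaborolidine (0.5 equiv), catecholborane, toluene, −78 → −30 °C
Reagents that add atoms: none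
Why: Corey–Bakshi–Shibata reduction: the catalyst distinguishes the quaternary C4 flank from the C2 methylene flank, and the (S) catalyst should deliver hydride to the β face, giving the C3 alcohol α (cis to the C1 oxygen); catecholborane does not hydroborate the side-chain alkene at this temperature.

Step 19
Reactants: 30 C3α-alcohol
Product: 31 C3β-chloride
Conditions: PPh3, N-chlorosuccinimide, THF, 0 °C → rt
Reagents that add atoms: N-chlorosuccinimide, ClN1C(=O)CCC1=O
Why: Appel-type chlorination: chloride displaces the oxyphosphonium group by SN2 with inversion to give the β chloride, under neutral conditions (succinimide takes up the proton) that spare the acetal and silyl ethers; the reaction type is known on neopentylic cyclohexanols, where elimination is the competing path.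

Step 20
Reactants: 31 C3β-chloride
Product: 32 methyl enol ether
Conditions: Me3SiOTf, i-Pr2NEt, CH2Cl2, −20 → 0 °C
Reagents that add atoms: none
Why: Silyl triflate ionises the dimethyl acetal to the oxocarbenium ion and the amine removes the C9 proton (elimination of methanol from an acetal); C10 is quaternary, so only the C9=C11 enol ether can form.

Step 21
Reactants: 32 methyl enol ether
Product: 33 C7 alcohol
Conditions: i-Bu2AlH, CH2Cl2, −78 °C
Reagents that add atoms: none
Why: Reductive cleavage of the pivalate ester under non-acidic conditions leaves the enol ether, the silyl ethers and the chloride untouched.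

Step 22
Reactants: 33 C7 alcohol
Product: 34 C7 aldehyde
Conditions: Dess–Martin periodinane, pyridine, CH2Cl2, 0 °C
Reagents that add atoms: none
Why: Dess–Martin oxidation, buffered so that the acetic acid formed cannot hydrolyse the enol ether.

Step 23
Reactants: 34 C7 aldehyde
Product: 35 β-hydroxy ester
Conditions: LiN(i-Pr)2, MeOAc, THF, −78 °C; then 34, −78 °C
Reagents that add atoms: methyl acetate, COC(C)=O
Why: Aldol addition of the preformed lithium enolate of methyl acetate adds C8 and the ester; the C7 carbinol configuration is irrelevant because it is oxidised in step 24.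

Step 24
Reactants: 35 β-hydroxy ester
Product: 36 keto ester enol ether
Conditions: Dess–Martin periodinane, NaHCO3, CH2Cl2, 0 °C → rt
Reagents that add atoms: none
Why: Dess–Martin oxidation of the β-hydroxy ester gives the β-keto ester without acid or base strong enough to touch the enol ether or the chloride.

**Ring B and end game (steps 25–28)**

Step 25
Reactants: 36 keto ester enol ether
Product: 37 trans-decalin enol acetal
Conditions: reticulated vitreous carbon anode, Pt cathode, undivided cell, constant current (2.2 F/mol), LiClO4 (0.1 M), 2,6-lutidine, MeOH/THF, rt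
Reagents that add atoms: methanol, CO
Why: This is an anodic oxidative radical cyclization of the known anodic olefin coupling type (1,3-dicarbonyl onto enol ether): with 2,6-lutidine as base the enolised keto ester is oxidised at the carbon anode to an electrophilic C8 radical (oxidation of the enol ether to its radical cation and capture by the enol leads to the same intermediate), which adds to the nucleophilic β-carbon C9 of the enol ether, and the α-methoxy radical at C11 is then oxidised to the oxocarbenium ion and captured by methanol as the dimethyl acetal. Ring B (C5, C6, C7, C8, C9, C10) closes in the 6-exo-trig mode by forming C8–C9. Because C8 and C9 both lie outside the ring fusion, the trans disposition of the two arms on ring A translates directly into the trans-fused decalin, and closure is possible only from the ring A chair that holds both arms equatorial. The new C9 stereocentre should be set by a chair-like transition state with the methoxyvinyl group pseudo-equatorial on the forming ring, which places C11 β (equatorial, on the face of the C10 methyl), while C8 stays sp2 in the enol and carries no stereochemistry. The step needs oxidation of the enol/enol ether pair in preference to the isolated side-chain alkene, the chloride and the silyl ethers, which their much higher oxidation potentials should secure, and it needs methanol rather than the enol oxygen as the trap, which is secured because O-capture at C11 would create a bridgehead alkene.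

Step 26
Reactants: 37 trans-decalin enol acetal
Product: 39 enol triflate, via sodium enolate 38 (not isolated)
Conditions: NaH, THF, 0 °C; PhNTf2, 0 °C → rt
Reagents that add atoms: N-phenylbis(trifluoromethanesulfonimide), FC(F)(F)S(=O)(=O)N(c1ccccc1)S(=O)(=O)C(F)(F)F; sodium hydride, [Na+].[H-] (sodium of 38 only)
Why: O-Sulfonylation of the β-keto ester enolate with the mild triflating agent gives the enol triflate without disturbing the acetal or the silyl ethers.

Step 27
Reactants: 39 enol triflate
Product: 40 C7=C8 enoate
Conditions: Pd(PPh3)4 (5 mol%), HCO2H, Et3N, DMF, 60 °C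
Reagents that add atoms: none
Why: Palladium-catalysed formate reduction of the enol triflate (oxidative addition to zerovalent palladium, formate exchange, decarboxylation, reductive elimination) replaces the C7 oxygen by hydrogen and leaves the C7=C8 enoate.

Step 28
Reactants: 40 C7=C8 enoate
Product: 41 target CNP0167913.1
Conditions: 48% aq. HF, MeCN, 0 °C → rt
Reagents that add atoms: water, O
Why: Fluoride-mediated desilylation of both triethylsilyl ethers and acid hydrolysis of the dimethyl acetal in one mildly acidic medium should release the C1 and side-chain hydroxyls and the C11 aldehyde without base, so that the epimerisable C9 centre is not disturbed.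

**Compound list**
1 | 2-methylbut-3-yn-2-ol | CC(C)(O)C#C | starting material
2 | triethyl[(2-methylbut-3-yn-2-yl)oxy]silane | C#CC(C)(C)O[Si](CC)(CC)CC | intermediate
3 | lithium acetylide of 2 | [Li]C#CC(C)(C)O[Si](CC)(CC)CC | intermediate
4 | 4-methyl-4-(triethylsilyloxy)pent-2-yn-1-ol | OCC#CC(C)(C)O[Si](CC)(CC)CC | intermediate
5 | (E)-4-methyl-4-(triethylsilyloxy)pent-2-en-1-ol | OC/C=C/C(C)(C)O[Si](CC)(CC)CC | intermediate
6 | (E)-1-bromo-4-methyl-4-(triethylsilyloxy)pent-2-ene | BrC/C=C/C(C)(C)O[Si](CC)(CC)CC | intermediate
7 | but-3-en-1-ol | C=CCCO | starting material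
8 | but-3-en-1-yl pivalate | C=CCCOC(=O)C(C)(C)C | intermediate
9 | (E)-but-2-enal | C/C=C/C=O | starting material
10 | (E)-5-oxopent-3-en-1-yl pivalate | O=C/C=C/CCOC(=O)C(C)(C)C | intermediate
11 | tert-butyl 3-oxobutanoate | CC(=O)CC(=O)OC(C)(C)C | starting material
12 | Michael adduct, tert-butyl 2-acetyl-5-oxo-3-[2-(pivaloyloxy)ethyl]pentanoate (C-3 as drawn, C-2 epimers) | CC(=O)C(C(=O)OC(C)(C)C)[C@@H](CCOC(=O)C(C)(C)C)CC=O | intermediate
13 | (R)-5-[2-(pivaloyloxy)ethyl]cyclohex-2-en-1-one (C1 ketone, C2=C3, C5β arm) | CC(C)(C)C(=O)OCC[C@@H]1CC(=O)C=CC1 | intermediate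
14 | lithium dienolate of 13 (C1–OLi, C1=C10) | CC(C)(C)C(=O)OCC[C@H]1CC=CC(O[Li])=C1 | intermediate
15 | C10-methyl enone (major 10α-methyl epimer drawn) | CC(C)(C)C(=O)OCC[C@H]1CC=CC(=O)[C@@H]1C | intermediate
16 | lithium dienolate of 15 | CC(C)(C)C(=O)OCC[C@H]1CC=CC(O[Li])=C1C | intermediate
17 | ring A enone: C1 ketone, C2=C3, C5β-[2-(pivaloyloxy)ethyl], C10β-methyl, C10α-allyl | CC(C)(C)C(=O)OCC[C@H]1CC=CC(=O)[C@]1(C)CC=C | intermediate
18 | aldehyde: as 17 with C10α-(2-oxoethyl) | CC(C)(C)C(=O)OCC[C@H]1CC=CC(=O)[C@]1(C)CC=O | intermediate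
19 | as 17 with C10α-(2,2-dimethoxyethyl) | CC(C)(C)C(=O)OCC[C@H]1CC=CC(=O)[C@]1(C)CC(OC)OC | intermediate
20 | C1 ketone with 2α,3α-epoxide | CC(C)(C)C(=O)OCC[C@H]1C[C@@H]2O[C@@H]2C(=O)[C@]1(C)CC(OC)OC | intermediate
21 | allylic alcohol: C3α-OH, C1=C2 | CC(C)(C)C(=O)OCC[C@H]1C[C@H](O)C=C[C@]1(C)CC(OC)OC | intermediate
22 | transposed enone: C3 ketone, C1=C2 | CC(C)(C)C(=O)OCC[C@H]1CC(=O)C=C[C@]1(C)CC(OC)OC | intermediate
23 | lithium dienolate of 22 (C3–OLi, C3=C4) | CC(C)(C)C(=O)OCC[C@H]1C=C(O[Li])C=C[C@]1(C)CC(OC)OC | intermediate
24 | C4-methyl enone (major 4α-methyl epimer drawn) | CC(C)(C)C(=O)OCC[C@H]1[C@H](C)C(=O)C=C[C@]1(C)CC(OC)OC | intermediate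
25 | lithium dienolate of 24 | CC(C)(C)C(=O)OCC[C@H]1C(C)=C(O[Li])C=C[C@]1(C)CC(OC)OC | intermediate
26 | ring A enone: C3 ketone, C1=C2, C4β-methyl, C4α-[(E)-4-methyl-4-(triethylsilyloxy)pent-2-enyl], C5β-[2-(pivaloyloxy)ethyl], C10β-methyl, C10α-(2,2-dimethoxyethyl) | CC(C)(C)C(=O)OCC[C@H]1[C@](C)(C/C=C/C(C)(C)O[Si](CC)(CC)CC)C(=O)C=C[C@]1(C)CC(OC)OC | intermediate
27 | as 26, saturated, with C1α-(pinacolato)boryl | CC(C)(C)C(=O)OCC[C@H]1[C@](C)(C/C=C/C(C)(C)O[Si](CC)(CC)CC)C(=O)C[C@H](B2OC(C)(C)C(C)(C)O2)[C@]1(C)CC(OC)OC | intermediate
28 | C1α-hydroxy C3 ketone | CC(C)(C)C(=O)OCC[C@H]1[C@](C)(C/C=C/C(C)(C)O[Si](CC)(CC)CC)C(=O)C[C@H](O)[C@]1(C)CC(OC)OC | intermediate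
29 | C1α-triethylsilyloxy C3 ketone | CC(C)(C)C(=O)OCC[C@H]1[C@](C)(C/C=C/C(C)(C)O[Si](CC)(CC)CC)C(=O)C[C@H](O[Si](CC)(CC)CC)[C@]1(C)CC(OC)OC | intermediate
30 | C3α-alcohol, C1α-triethylsilyl ether | CC(C)(C)C(=O)OCC[C@H]1[C@](C)(C/C=C/C(C)(C)O[Si](CC)(CC)CC)[C@H](O)C[C@H](O[Si](CC)(CC)CC)[C@]1(C)CC(OC)OC | intermediate
31 | C3β-chloride, C1α-triethylsilyl ether, C10α-(2,2-dimethoxyethyl) | CC(C)(C)C(=O)OCC[C@H]1[C@](C)(C/C=C/C(C)(C)O[Si](CC)(CC)CC)[C@@H](Cl)C[C@H](O[Si](CC)(CC)CC)[C@]1(C)CC(OC)OC | intermediate
32 | as 31 with C10α-[(E)-2-methoxyvinyl] (E drawn) | CC(C)(C)C(=O)OCC[C@H]1[C@](C)(C/C=C/C(C)(C)O[Si](CC)(CC)CC)[C@@H](Cl)C[C@H](O[Si](CC)(CC)CC)[C@]1(C)/C=C/OC | intermediate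
33 | as 32 with C5β-(2-hydroxyethyl) | OCC[C@H]1[C@](C)(C/C=C/C(C)(C)O[Si](CC)(CC)CC)[C@@H](Cl)C[C@H](O[Si](CC)(CC)CC)[C@]1(C)/C=C/OC | intermediate
34 | as 32 with C5β-(2-oxoethyl) | O=CC[C@H]1[C@](C)(C/C=C/C(C)(C)O[Si](CC)(CC)CC)[C@@H](Cl)C[C@H](O[Si](CC)(CC)CC)[C@]1(C)/C=C/OC | intermediate
35 | as 32 with C5β-(2-hydroxy-4-methoxy-4-oxobutyl) (C7 epimers) | COC(=O)CC(O)C[C@H]1[C@](C)(C/C=C/C(C)(C)O[Si](CC)(CC)CC)[C@@H](Cl)C[C@H](O[Si](CC)(CC)CC)[C@]1(C)/C=C/OC | intermediate
36 | cyclization precursor: ring A with C1α-OSiEt3, C3β-Cl, C4 side chain, C5β keto ester arm, C10α-[(E)-2-methoxyvinyl] | COC(=O)CC(=O)C[C@H]1[C@](C)(C/C=C/C(C)(C)O[Si](CC)(CC)CC)[C@@H](Cl)C[C@H](O[Si](CC)(CC)CC)[C@]1(C)/C=C/OC | intermediate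
37 | trans-decalin with enolised C7/C8 keto ester and C9β-dimethoxymethyl | COC(=O)C1=C(O)C[C@H]2[C@](C)(C/C=C/C(C)(C)O[Si](CC)(CC)CC)[C@@H](Cl)C[C@H](O[Si](CC)(CC)CC)[C@]2(C)[C@H]1C(OC)OC | intermediate
38 | sodium enolate of 37 | COC(=O)C1=C(O[Na])C[C@H]2[C@](C)(C/C=C/C(C)(C)O[Si](CC)(CC)CC)[C@@H](Cl)C[C@H](O[Si](CC)(CC)CC)[C@]2(C)[C@H]1C(OC)OC | intermediate
39 | C7 enol triflate | COC(=O)C1=C(OS(=O)(=O)C(F)(F)F)C[C@H]2[C@](C)(C/C=C/C(C)(C)O[Si](CC)(CC)CC)[C@@H](Cl)C[C@H](O[Si](CC)(CC)CC)[C@]2(C)[C@H]1C(OC)OC | intermediate
40 | C7=C8 enoate, bis(triethylsilyl) ether, C11 dimethyl acetal | COC(=O)C1=CC[C@H]2[C@](C)(C/C=C/C(C)(C)O[Si](CC)(CC)CC)[C@@H](Cl)C[C@H](O[Si](CC)(CC)CC)[C@]2(C)[C@H]1C(OC)OC | intermediate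
41 | CNP0167913.1 | COC(=O)C1=CC[C@H]2[C@](C)(C/C=C/C(C)(C)O)[C@@H](Cl)C[C@H](O)[C@]2(C)[C@H]1C=O | target

**Step count**
Total steps: 28. Longest linear sequence: 24 (steps 5–28; the four-step bromide branch joins at step 15).

**Steps most likely to fail**

Step 19, chlorination at the neopentylic C3. Elimination of the activated oxygen toward C2, or a 1,2-shift from the neighbouring quaternary C4, may outrun the hindered SN2 displacement. Fallback: activation and displacement are separated. Starting from compound 30, the alcohol is converted with Tf2O and pyridine (CH2Cl2, −40 °C) into the C3α trifluoromethanesulfonate F1. This is displaced with inversion by Bu4NCl in toluene at −20 °C → rt, and the route is rejoined at compound 31.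

Step 25, the anodic ring closure. Over-oxidation or anodic methanolysis of the enol ether may occur before C8–C9 bond formation, and facial control at C9 may be incomplete. Fallback: starting from compound 36, the same bond is closed with chemical one-electron oxidants, Mn(OAc)3·2H2O and Cu(OAc)2·H2O in degassed MeOH at rt. Trivalent manganese generates the C8 radical from the enol, divalent copper oxidises the C11 radical, and methanol traps the cation. This rejoins the route at compound 37 and passes through no new isolated compound (entry F0).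

Step 16, conjugate borylation. Addition to the β-carbon next to the quaternary C10 may be slow, and the ligand may not override the substrate's own facial bias. Fallback: starting from compound 26, Weitz–Scheffer epoxidation (t-BuOOH, DBU, CH2Cl2) gives the C1,C2-epoxy ketone F2, the α-epoxide being separated from its epimer if both form. SmI2 (THF/MeOH, −78 °C) then cleaves the α C–O bond reductively to the β-hydroxy ketone, and the route is rejoined at compound 28.

**Further compounds**
F1 | step 19 | C3α-trifluoromethanesulfonate of 30 | CC(C)(C)C(=O)OCC[C@H]1[C@](C)(C/C=C/C(C)(C)O[Si](CC)(CC)CC)[C@H](OS(=O)(=O)C(F)(F)F)C[C@H](O[Si](CC)(CC)CC)[C@]1(C)CC(OC)OC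
F0 | step 25 | none | none
F2 | step 16 | C3 ketone with 1α,2α-epoxide derived from 26 | CC(C)(C)C(=O)OCC[C@H]1[C@](C)(C/C=C/C(C)(C)O[Si](CC)(CC)CC)C(=O)[C@@H]2O[C@@H]2[C@]1(C)CC(OC)OC
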